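**Retrosynthetic overview**
1. Numbering is drimane-type (ring A: C1–C5 and C10; ring B: C5–C10; β is the face of the C10 methyl). The endgame is functional-group change only: C11 acetal → CHO, Δ6 → Δ7 enoate, prenyl group → (R)-isopropenyl carbinol, and C3 ketone → equatorial C3–Cl via enol triflate, alkenyl chloride and HAT hydrogenation.
2. Key disconnection: the ring-fusion bond C5–C10 together with C8–C9, by an endo intramolecular Diels–Alder reaction of an open-chain trienal. Rings A and B close together in this step; no carbocycle exists before it.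
3. Enabling feature: ring B is a cyclohexene whose C9 carries the formyl group next to the quaternary fusion carbon C10. This is the retron of an (E)-C9=C10 enal adding to a C5–C8 diene, with the four ring A carbons C1–C4 as tether, held in one chair by the quaternary C4 and the C1 silyloxy group.
4. The trienal comes from an aldol union (bond C1–C2) of a C2–C8 methyl ketone with a five-carbon enal acetal (C1, C9–C11 and the C10 methyl).
5. The quaternary C4 comes from geraniol by Sharpless epoxidation and a stereospecific epoxy silyl ether → aldehyde rearrangement.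

Key step: step 12

Assumption: (2E)-4,4-dimethoxy-2-methylbut-2-enal and trimethyl 4-phosphonocrotonate are taken as purchasable building blocks.

**Route**

Step 1
Reactants: 1 geraniol
Product: 2 (2R,3R)-2,3-epoxygeraniol
Conditions: Ti(OiPr)4 (cat.), D-(−)-diethyl tartrate (cat.), t-BuOOH, 4 Å molecular sieves, CH2Cl2, −20 °C
Reagents that add atoms: tert-butyl hydroperoxide, CC(C)(C)OO
Why: Sharpless asymmetric epoxidation of the allylic alcohol, in which the D-tartrate catalyst delivers oxygen to the face that gives the (2R,3R)-epoxide whose chirality later becomes C4.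

Step 2
Reactants: 2 (2R,3R)-2,3-epoxygeraniol
Product: 3 tert-butyldimethylsilyl ether of (2R,3R)-2,3-epoxygeraniol
Conditions: TBSCl, imidazole, DMF, rt
Reagents that add atoms: tert-butyldimethylsilyl chloride, CC(C)(C)[Si](C)(C)Cl
Why: Standard silylation of the primary alcohol, which supplies the siloxymethyl group that migrates in the next step.

Step 3
Reactants: 3 tert-butyldimethylsilyl ether of (2R,3R)-2,3-epoxygeraniol
Product: 4 (2R)-2-{[(tert-butyldimethylsilyl)oxy]methyl}-2,6-dimethylhept-5-enal
Conditions: methylaluminum bis(4-bromo-2,6-di-tert-butylphenoxide) (20 mol %), CH2Cl2, −78 to −20 °C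
Reagents that add atoms: none
Why: Bulky aluminium Lewis acid-catalysed rearrangement of an epoxy silyl ether to a β-siloxy aldehyde (semipinacol-type 1,2-shift), in which the tertiary C–O bond ionises and the siloxymethyl group migrates anti to it, so that the epoxide chirality is transferred to the new quaternary centre (future C4).

Step 4
Reactants: 4 (2R)-2-{[(tert-butyldimethylsilyl)oxy]methyl}-2,6-dimethylhept-5-enal; 5 trimethyl 4-phosphonocrotonate
Product: 6 methyl (2E,4E,6S)-6-{[(tert-butyldimethylsilyl)oxy]methyl}-6,10-dimethylundeca-2,4,9-trienoate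
Conditions: LiN(SiMe3)2, THF, −78 to 0 °C
Reagents that add atoms: none
Why: Vinylogous Horner–Wadsworth–Emmons olefination of the non-enolisable aldehyde, which installs the (E,E)-dienoate that is the C5–C8 diene with its ester carbon.

Step 5
Reactants: 6 methyl (2E,4E,6S)-6-{[(tert-butyldimethylsilyl)oxy]methyl}-6,10-dimethylundeca-2,4,9-trienoate
Product: 7 methyl (2E,4E,6S)-6-(hydroxymethyl)-6,10-dimethylundeca-2,4,9-trienoate
Conditions: HF·pyridine, pyridine, THF, 0 °C to rt
Reagents that add atoms: none
Why: Fluoride cleavage of the primary silyl ether under buffered conditions that leave the dienoate and the trisubstituted olefin untouched.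

Step 6
Reactants: 7 methyl (2E,4E,6S)-6-(hydroxymethyl)-6,10-dimethylundeca-2,4,9-trienoate
Product: 8 methyl (2E,4E,6S)-6-formyl-6,10-dimethylundeca-2,4,9-trienoate
Conditions: Dess–Martin periodinane, CH2Cl2, rt
Reagents that add atoms: none
Why: Dess–Martin oxidation of the neopentyl primary alcohol to an aldehyde that can neither enolise nor conjugate because C4 is quaternary.

Step 7
Reactants: 8 methyl (2E,4E,6S)-6-formyl-6,10-dimethylundeca-2,4,9-trienoate
Product: 9 methyl (2E,4E,6S)-6-(1-hydroxyethyl)-6,10-dimethylundeca-2,4,9-trienoate (both carbinol epimers)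
Conditions: MeMgBr (1.1 equiv), THF, −78 °C
Reagents that add atoms: methylmagnesium bromide, C[Mg]Br
Why: Grignard addition to the aldehyde, which at −78 °C should be much faster than attack on the dienoate; the new carbinol centre is removed in the next step.

Step 8
Reactants: 9 methyl (2E,4E,6S)-6-(1-hydroxyethyl)-6,10-dimethylundeca-2,4,9-trienoate
Product: 10 methyl (2E,4E,6S)-6-acetyl-6,10-dimethylundeca-2,4,9-trienoate
Conditions: Dess–Martin periodinane, CH2Cl2, rt
Reagents that add atoms: none
Why: Dess–Martin oxidation to the methyl ketone, whose only enolisable position is the methyl group (future C2).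

Step 9
Reactants: 10 methyl (2E,4E,6S)-6-acetyl-6,10-dimethylundeca-2,4,9-trienoate; 11 (2E)-4,4-dimethoxy-2-methylbut-2-enal
Product: 13 methyl (2E,4E,6S)-6-[(3S,4E)-3-hydroxy-6,6-dimethoxy-4-methylhex-4-enoyl]-6,10-dimethylundeca-2,4,9-trienoate, via diisopinocampheylboron enolate 12 (not isolated)
Conditions: Ipc2BCl (a single enantiomer, whichever gives the (S)-carbinol), Et3N, Et2O, 0 °C; then 11, −78 to −20 °C; then H2O2, MeOH, pH 7 buffer, 0 °C
Reagents that add atoms: none
Why: Paterson boron aldol reaction, in which the Ipc2B enolate of the methyl ketone is expected to add to the si face of the α-branched enal under reagent control and set the C1 carbinol as (S); the minor C1 epimer is a diastereomer and is removed by chromatography.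

Step 10
Reactants: 13 methyl (2E,4E,6S)-6-[(3S,4E)-3-hydroxy-6,6-dimethoxy-4-methylhex-4-enoyl]-6,10-dimethylundeca-2,4,9-trienoate
Product: 14 methyl (2E,4E,6S)-6-[(3S,4E)-3-[(tert-butyldimethylsilyl)oxy]-6,6-dimethoxy-4-methylhex-4-enoyl]-6,10-dimethylundeca-2,4,9-trienoate
Conditions: TBSCl, imidazole, DMAP (cat.), DMF, rt
Reagents that add atoms: tert-butyldimethylsilyl chloride, CC(C)(C)[Si](C)(C)Cl
Why: Silylation of the β-hydroxy ketone, which blocks retro-aldol and elimination and provides the group that steers the cycloaddition.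

Step 11
Reactants: 14 methyl (2E,4E,6S)-6-[(3S,4E)-3-[(tert-butyldimethylsilyl)oxy]-6,6-dimethoxy-4-methylhex-4-enoyl]-6,10-dimethylundeca-2,4,9-trienoate
Product: 15 methyl (2E,4E,6S)-6-[(3S,4E)-3-[(tert-butyldimethylsilyl)oxy]-4-methyl-6-oxohex-4-enoyl]-6,10-dimethylundeca-2,4,9-trienoate
Conditions: pyridinium p-toluenesulfonate (cat.), acetone–H2O, rt
Reagents that add atoms: water, O
Why: Mild acid hydrolysis of the allylic dimethyl acetal, which is far more labile than the secondary silyl ether, to unveil the (E)-enal dienophile.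

Step 12
Reactants: 15 methyl (2E,4E,6S)-6-[(3S,4E)-3-[(tert-butyldimethylsilyl)oxy]-4-methyl-6-oxohex-4-enoyl]-6,10-dimethylundeca-2,4,9-trienoate
Product: 16 trans-fused cycloadduct (drimane numbering: 1α-OTBS; 3-oxo; 4β-methyl; 4α-(4-methylpent-3-enyl); 5α-H; 6-ene; 8β-CO2Me; 9β-CHO; 10β-methyl)
Conditions: Me2AlCl (1.2 equiv), CH2Cl2, −78 to −10 °C
Reagents that add atoms: none
Why: A concerted, asynchronous normal-demand [4+2] cycloaddition of the Me2AlCl-complexed (E)-enal C9=C10 with the (E,E)-diene C5–C8; the closest known reaction type is the Lewis acid-promoted type 1 intramolecular Diels–Alder reaction of (2E,7E,9E)-deca-2,7,9-trienals to trans-fused octalins, including β-methyl enals that create an angular methyl. Ring B closes as the cycloaddition ring (bonds C5–C10 and C8–C9), and ring A closes at the same time because the four-carbon tether C1–C4 is folded into a chair that the new C5–C10 bond completes. Suprafacial addition transfers the (E)-enal geometry into the cis relationship of C10 methyl and C9 formyl and the (E,E)-diene geometry into C5 and C8, and the endo position of the complexed formyl group places C5–H trans to the angular methyl (trans-decalin, 9β-CHO). Which pair of π faces reacts is decided by the chair of the tether: the C1 silyloxy group is expected to sit axial, in the plane of the dienophile and anti to the C10 methyl (allylic 1,2-strain, and the C–O bond kept out of alignment with the electron-poor π system), which puts the C4 methyl axial and the 4-methylpent-3-enyl chain equatorial as in the target. The step therefore needs endo over exo selectivity, secured by the Lewis acid, and one π-face pair, secured by the C1 stereocentre; the quaternary C4 and the substituted C1 also favour the coiled reactive conformer.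

Step 13
Reactants: 16 trans-fused cycloadduct (9β-CHO)
Product: 17 dimethyl acetal of the cycloadduct (1α-OTBS; 3-oxo; 6-ene; 8β-CO2Me; 9β-CH(OMe)2)
Conditions: HC(OMe)3, pyridinium p-toluenesulfonate (cat.), MeOH, rt
Reagents that add atoms: trimethyl orthoformate, COC(OC)OC
Why: Acid-catalysed acetalisation with orthoformate masks the epimerisable C9 aldehyde, while the hindered C3 ketone next to the quaternary C4 should not ketalise under these conditions.

Step 14
Reactants: 17 dimethyl acetal of the cycloadduct
Product: 19 C3 enol triflate (2-ene; 1α-OTBS; 6-ene; 8β-CO2Me; 9β-CH(OMe)2), via potassium enolate 18 (not isolated)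
Conditions: KN(SiMe3)2, THF, −78 °C; then PhNTf2, −78 to 0 °C
Reagents that add atoms: N-phenylbis(trifluoromethanesulfonimide), O=S(=O)(N(c1ccccc1)S(=O)(=O)C(F)(F)F)C(F)(F)F
Why: Kinetic enolisation of the C3 ketone can only go toward C2 because C4 is quaternary, and O-sulfonylation of the enolate gives the enol triflate.

Step 15
Reactants: 19 C3 enol triflate
Product: 20 alkenyl chloride (3-chloro-2-ene; 1α-OTBS; 6-ene; 8β-CO2Me; 9β-CH(OMe)2)
Conditions: Ni(OAc)2·4H2O (cat.), 1,5-cyclooctadiene, Zn (cat.), LiCl, DMA–THF, rt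
Reagents that add atoms: lithium chloride, [Li+].[Cl-]
Why: Nickel-catalysed halide exchange of an enol triflate (oxidative addition to zerovalent nickel formed in the flask, triflate-for-chloride exchange, C–Cl reductive elimination), which should leave ester, acetal and olefins untouched.

Step 16
Reactants: 20 alkenyl chloride (1α-OTBS)
Product: 21 allylic alcohol (3-chloro-2-ene; 1α-OH; 6-ene; 8β-CO2Me; 9β-CH(OMe)2)
Conditions: HF·pyridine, pyridine, THF, rt
Reagents that add atoms: none
Why: Fluoride removal of the silyl ether frees the C1 hydroxyl before the radical hydrogenation, so that the α face of C3 is not screened by a bulky axial silyloxy group.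

Step 17
Reactants: 21 allylic alcohol
Product: 22 side-chain (R)-epoxide (3-chloro-2-ene; 1α-OH; 6-ene; 8β-CO2Me; 9β-CH(OMe)2)
Conditions: D-fructose-derived Shi ketone (0.3 equiv), KHSO5 (Oxone), K2CO3, Bu4NHSO4, MeCN–CH2(OMe)2–aq. Na2B4O7 buffer, 0 °C
Reagents that add atoms: potassium peroxymonosulfate, [K+].[O-]S(=O)(=O)OO
Why: Shi asymmetric epoxidation, in which the chiral dioxirane should attack the electron-rich trisubstituted side-chain olefin in preference to the hindered cis-disubstituted ring B olefin and the electron-poor chloroolefin, and sets the (R)-configured C–O bond of the future carbinol by reagent control.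

Step 18
Reactants: 22 side-chain (R)-epoxide
Product: 23 3β-chloride (1α-OH; 3β-Cl; 6-ene; 8β-CO2Me; 9β-CH(OMe)2; side-chain epoxide)
Conditions: Mn(dpm)3 (cat.; dpm = 2,2,6,6-tetramethylheptane-3,5-dionate), PhSiH3, t-BuOOH, i-PrOH, rt
Reagents that add atoms: none
Why: Metal hydride hydrogen-atom-transfer hydrogenation of a haloalkene (Shenvi type), in which a hydrogen atom adds to C2, the chlorine-stabilised C3 radical takes up hydrogen axially on the α face to give the favoured equatorial 3β-chloride without C–Cl cleavage, and the cis-disubstituted ring B olefin is a poor acceptor.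

Step 19
Reactants: 23 3β-chloride with side-chain epoxide
Product: 24 (R)-isopropenyl carbinol (1α-OH; 3β-Cl; 6-ene; 8β-CO2Me; 9β-CH(OMe)2)
Conditions: Cp2TiCl2 (cat.), Mn, 2,4,6-collidine·HCl, THF, rt
Reagents that add atoms: none
Why: Titanocene-catalysed radical isomerisation of a trisubstituted epoxide to an allylic alcohol, in which Cp2TiCl (trivalent titanium regenerated by Mn) cleaves the tertiary C–O bond and the tertiary radical is trapped by a second Cp2TiCl and loses a methyl hydrogen to give the isopropenyl group, the secondary (R) C–O bond staying intact.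

Step 20
Reactants: 24 (R)-isopropenyl carbinol (6-ene)
Product: 25 conjugated ester (7-ene; 1α-OH; 3β-Cl; 9β-CH(OMe)2)
Conditions: DBU, toluene, 50 °C
Reagents that add atoms: none
Why: Base-mediated β,γ to α,β isomerisation of the unsaturated ester through its dienolate gives the conjugated trisubstituted Δ7 enoate, and C9 keeps its configuration because it is not acidic while the aldehyde is an acetal.

Step 21
Reactants: 25 conjugated ester (9β-CH(OMe)2)
Product: 26 target CNP0159496.2
Conditions: pyridinium p-toluenesulfonate (cat.), acetone–H2O, rt to 40 °C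
Reagents that add atoms: water, O
Why: Mild buffered hydrolysis of the dimethyl acetal should release the C9 aldehyde without epimerisation, olefin migration or loss of the allylic alcohol.

**Compound list**
1 | geraniol, (2E)-3,7-dimethylocta-2,6-dien-1-ol | CC(C)=CCC/C(C)=C/CO | starting material
2 | (2R,3R)-2,3-epoxygeraniol | OC[C@H]1O[C@]1(C)CCC=C(C)C | intermediate
3 | tert-butyldimethylsilyl ether of (2R,3R)-2,3-epoxygeraniol | CC(C)(C)[Si](C)(C)OC[C@H]1O[C@]1(C)CCC=C(C)C | intermediate
4 | (2R)-2-{[(tert-butyldimethylsilyl)oxy]methyl}-2,6-dimethylhept-5-enal | O=C[C@@](C)(CO[Si](C)(C)C(C)(C)C)CCC=C(C)C | intermediate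
5 | trimethyl 4-phosphonocrotonate, methyl (2E)-4-(dimethoxyphosphoryl)but-2-enoate | COC(=O)/C=C/CP(=O)(OC)OC | starting material
6 | methyl (2E,4E,6S)-6-{[(tert-butyldimethylsilyl)oxy]methyl}-6,10-dimethylundeca-2,4,9-trienoate | COC(=O)/C=C/C=C/[C@@](C)(CO[Si](C)(C)C(C)(C)C)CCC=C(C)C | intermediate
7 | methyl (2E,4E,6S)-6-(hydroxymethyl)-6,10-dimethylundeca-2,4,9-trienoate | COC(=O)/C=C/C=C/[C@@](C)(CO)CCC=C(C)C | intermediate
8 | methyl (2E,4E,6S)-6-formyl-6,10-dimethylundeca-2,4,9-trienoate | COC(=O)/C=C/C=C/[C@@](C)(C=O)CCC=C(C)C | intermediate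
9 | methyl (2E,4E,6S)-6-(1-hydroxyethyl)-6,10-dimethylundeca-2,4,9-trienoate (both carbinol epimers) | COC(=O)/C=C/C=C/[C@@](C)(C(C)O)CCC=C(C)C | intermediate
10 | methyl (2E,4E,6S)-6-acetyl-6,10-dimethylundeca-2,4,9-trienoate | COC(=O)/C=C/C=C/[C@@](C)(C(C)=O)CCC=C(C)C | intermediate
11 | (2E)-4,4-dimethoxy-2-methylbut-2-enal | O=C/C(C)=C/C(OC)OC | starting material
12 | diisopinocampheylboron enolate of 10 (not isolated; the structure does not show the hand of the Ipc groups) | COC(=O)/C=C/C=C/[C@@](C)(C(=C)OB(C1CC2CC(C1C)C2(C)C)C1CC2CC(C1C)C2(C)C)CCC=C(C)C | intermediate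
13 | methyl (2E,4E,6S)-6-[(3S,4E)-3-hydroxy-6,6-dimethoxy-4-methylhex-4-enoyl]-6,10-dimethylundeca-2,4,9-trienoate | COC(=O)/C=C/C=C/[C@@](C)(C(=O)C[C@H](O)/C(C)=C/C(OC)OC)CCC=C(C)C | intermediate
14 | methyl (2E,4E,6S)-6-[(3S,4E)-3-[(tert-butyldimethylsilyl)oxy]-6,6-dimethoxy-4-methylhex-4-enoyl]-6,10-dimethylundeca-2,4,9-trienoate | COC(=O)/C=C/C=C/[C@@](C)(C(=O)C[C@H](O[Si](C)(C)C(C)(C)C)/C(C)=C/C(OC)OC)CCC=C(C)C | intermediate
15 | methyl (2E,4E,6S)-6-[(3S,4E)-3-[(tert-butyldimethylsilyl)oxy]-4-methyl-6-oxohex-4-enoyl]-6,10-dimethylundeca-2,4,9-trienoate | COC(=O)/C=C/C=C/[C@@](C)(C(=O)C[C@H](O[Si](C)(C)C(C)(C)C)/C(C)=C/C=O)CCC=C(C)C | intermediate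
16 | trans-fused cycloadduct (1α-OTBS; 3-oxo; 4β-methyl; 4α-(4-methylpent-3-enyl); 5α-H; 6-ene; 8β-CO2Me; 9β-CHO; 10β-methyl) | CC(C)=CCC[C@]1(C)C(=O)C[C@H](O[Si](C)(C)C(C)(C)C)[C@]2(C)[C@@H](C=O)[C@@H](C(=O)OC)C=C[C@@H]12 | intermediate
17 | dimethyl acetal of 16 | CC(C)=CCC[C@]1(C)C(=O)C[C@H](O[Si](C)(C)C(C)(C)C)[C@]2(C)[C@@H](C(OC)OC)[C@@H](C(=O)OC)C=C[C@@H]12 | intermediate
18 | potassium C2–C3 enolate of 17 (not isolated) | CC(C)=CCC[C@]1(C)C([O-])=C[C@H](O[Si](C)(C)C(C)(C)C)[C@]2(C)[C@@H](C(OC)OC)[C@@H](C(=O)OC)C=C[C@@H]12.[K+] | intermediate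
19 | C3 enol triflate (2-ene) | CC(C)=CCC[C@]1(C)C(OS(=O)(=O)C(F)(F)F)=C[C@H](O[Si](C)(C)C(C)(C)C)[C@]2(C)[C@@H](C(OC)OC)[C@@H](C(=O)OC)C=C[C@@H]12 | intermediate
20 | alkenyl chloride (3-chloro-2-ene; 1α-OTBS) | CC(C)=CCC[C@]1(C)C(Cl)=C[C@H](O[Si](C)(C)C(C)(C)C)[C@]2(C)[C@@H](C(OC)OC)[C@@H](C(=O)OC)C=C[C@@H]12 | intermediate
21 | allylic alcohol (3-chloro-2-ene; 1α-OH) | CC(C)=CCC[C@]1(C)C(Cl)=C[C@H](O)[C@]2(C)[C@@H](C(OC)OC)[C@@H](C(=O)OC)C=C[C@@H]12 | intermediate
22 | side-chain (R)-epoxide of 21 | CC3(C)O[C@@H]3CC[C@]1(C)C(Cl)=C[C@H](O)[C@]2(C)[C@@H](C(OC)OC)[C@@H](C(=O)OC)C=C[C@@H]12 | intermediate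
23 | 3β-chloride with side-chain (R)-epoxide (1α-OH; 6-ene) | CC3(C)O[C@@H]3CC[C@]1(C)[C@@H](Cl)C[C@H](O)[C@]2(C)[C@@H](C(OC)OC)[C@@H](C(=O)OC)C=C[C@@H]12 | intermediate
24 | (R)-isopropenyl carbinol (1α-OH; 3β-Cl; 6-ene; acetal) | C=C(C)[C@H](O)CC[C@]1(C)[C@@H](Cl)C[C@H](O)[C@]2(C)[C@@H](C(OC)OC)[C@@H](C(=O)OC)C=C[C@@H]12 | intermediate
25 | conjugated ester (7-ene; acetal) | C=C(C)[C@H](O)CC[C@]1(C)[C@@H](Cl)C[C@H](O)[C@]2(C)[C@@H](C(OC)OC)C(C(=O)OC)=CC[C@@H]12 | intermediate
26 | CNP0159496.2 | C=C(C)[C@H](O)CC[C@]1(C)[C@@H](Cl)C[C@H](O)[C@]2(C)[C@@H](C=O)C(C(=O)OC)=CC[C@@H]12 | target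

**Step count and risks**

Total step count: 21. Longest linear sequence: 21 steps (1 to 26); 5 and 11 are purchased.

Steps most likely to fail:

1. Step 12. The ester-terminated diene is electron-poor and may add too slowly to the complexed enal, so that loss of the β-silyloxy group or exo closure competes. The C1 silyloxy group may also take the equatorial instead of the axial position, which would erode π-facial selectivity. Fallback: a cationic (Gassman-type) Diels–Alder reaction. Acetal 14 is treated with Me3SiOTf (cat.) in CH2Cl2 at −78 °C, so that the far more electrophilic vinyl oxocarbenium ion is the dienophile and the acetal is regenerated after cycloaddition. This sets out from 14 and returns to the route at 17, passing by 15 and 16; it makes no new compound (F0).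

2. Step 18. Hydrogen atom transfer may also reach the ring B olefin (over-reduction), or the C3 radical may take up hydrogen from the β face and give the axial chloride. Fallback: introduce the chloride by substitution. Ketone 17 is reduced with LiBH(s-Bu)3 in THF at −78 °C; attack from the equatorial direction should give the axial 3α-alcohol F1. Appel chlorination (PPh3, CCl4, pyridine, warm) with inversion should give the equatorial 3β-chloride F2; this displacement next to the quaternary C4 is expected to be slow. HF·pyridine then removes the silyl group to give the 1α-alcohol F3, and Shi epoxidation of F3 as in step 17 returns to the route at 23.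

3. Step 15. Oxidative addition of nickel into the hindered enol triflate next to the quaternary C4 may be slow, leaving protodetriflation or recovered triflate. Fallback: convert ketone 17 directly into alkenyl chloride 20 with (PhO)3P, Cl2 and Et3N in CH2Cl2 at −78 °C to rt (chlorophosphonium-mediated ketone to vinyl chloride conversion). This sets out from 17 and returns at 20, passing by 18 and 19; it makes no new compound (F0).

Further compounds
F0 | step 12 | none | none
F1 | step 18 | 3α-alcohol from 17 (1α-OTBS; 3α-OH; 6-ene; 8β-CO2Me; 9β-CH(OMe)2) | CC(C)=CCC[C@]1(C)[C@H](O)C[C@H](O[Si](C)(C)C(C)(C)C)[C@]2(C)[C@@H](C(OC)OC)[C@@H](C(=O)OC)C=C[C@@H]12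
F2 | step 18 | 3β-chloride silyl ether (1α-OTBS; 3β-Cl; 6-ene) | CC(C)=CCC[C@]1(C)[C@@H](Cl)C[C@H](O[Si](C)(C)C(C)(C)C)[C@]2(C)[C@@H](C(OC)OC)[C@@H](C(=O)OC)C=C[C@@H]12
F3 | step 18 | 3β-chloride 1α-alcohol (prenyl side chain; 6-ene) | CC(C)=CCC[C@]1(C)[C@@H](Cl)C[C@H](O)[C@]2(C)[C@@H](C(OC)OC)[C@@H](C(=O)OC)C=C[C@@H]12
F0 | step 15 | none | none
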